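The decalin is cut through ring B (C1–C2–C3–C4=C5–C6, cadinane numbering): C2–C3–C4 with the C15 carbon is added to a ring A cyclohexanone as one three-carbon unit. The key step exploits that C1 is α to C10 (the future exocyclic methylene carbon, carried as a ketone) and that C5 is a formyl group on C6. The C1 β-keto ester enolate opens a cyclopropylphosphonium salt (C1–C2), and the ylide so released olefinates the formyl group (C4=C5), closing ring B in one operation. The precursor is a monocyclic cyclohexanone bearing an allyl ester at C1, the formyl group at C6, the C11–C12 acetate arm at C7 and a boronate as masked C8 hydroxyl.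

Key step: step 5

Remark (numbering): ring A = C1, C6, C7, C8, C9, C10; ring B = C1 to C6; C7 carries C11 (with C12 and C13), C8 the ester oxygen, C10 the exocyclic C14, C4 the C15 carbon.
Remark (chemistry): the C1 centre of 5 to 12 is enolisable or quaternary and is reset in step 6, so it is left undefined. Compound 2 is sold as an aqueous solution and is taken up in CH2Cl2 and dried before use.

Step 1
Reactants: 1 allyl acetoacetate; 2 2,2-dimethoxyacetaldehyde
Product: 3 allyl 2-acetyl-4,4-dimethoxybut-2-enoate (E/Z mixture)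
Conditions: piperidine (10 mol%), AcOH (10 mol%), MgSO4, CH2Cl2, 0 °C to rt
Reagents that add atoms: none
Why: Knoevenagel condensation of the active methylene with a non-enolisable, activated aldehyde; both alkene isomers are usable because they interconvert under the amine catalysis of step 2.

Step 2
Reactants: 3 allyl 2-acetyl-4,4-dimethoxybut-2-enoate; 4 tert-butyl 4-oxobutanoate
Product: 6 allyl (5S,6R)-5-(2-tert-butoxy-2-oxoethyl)-6-(dimethoxymethyl)-2-oxocyclohex-3-ene-1-carboxylate, via syn Michael adduct 5 (not isolated)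
Conditions: (S)-α,α-diphenylprolinol trimethylsilyl ether (10 mol%), PhCO2H (10 mol%), toluene, 0 °C to rt; then piperidine/AcOH (20 mol%), 40 °C
Reagents that add atoms: none
Why: Enamine-catalysed asymmetric Michael addition of the aldehyde to the alkylidene β-keto ester (the catalyst shields one enamine face and the synclinal transition state should give the syn adduct, fixing C7 and C6), followed by amine-catalysed intramolecular aldol condensation of the acetyl methyl (C9) onto the aldehyde (C8); C7, γ to the new enone, can settle trans to C6 through the dienamine, whereas C6 cannot epimerise.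

Step 3
Reactants: 6 allyl (5S,6R)-5-(2-tert-butoxy-2-oxoethyl)-6-(dimethoxymethyl)-2-oxocyclohex-3-ene-1-carboxylate
Product: 7 allyl (4R,5S,6R)-5-(2-tert-butoxy-2-oxoethyl)-6-(dimethoxymethyl)-2-oxo-4-(4,4,5,5-tetramethyl-1,3,2-dioxaborolan-2-yl)cyclohexane-1-carboxylate
Conditions: CuCl (5 mol%), Xantphos (5 mol%), NaOtBu (10 mol%), B2pin2 (1.1 equiv), MeOH (2 equiv), THF, rt
Reagents that add atoms: bis(pinacolato)diboron, CC1(C)OB(OC1(C)C)B1OC(C)(C)C(C)(C)O1
Why: Copper-catalysed conjugate borylation of the enone; the boryl copper should add to C8 anti to the adjacent C7 arm (trans-3,4 rule for 4-substituted cyclohexenones), giving a masked C8 hydroxyl that cannot β-eliminate in the basic steps ahead.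

Step 4
Reactants: 7 allyl (4R,5S,6R)-5-(2-tert-butoxy-2-oxoethyl)-6-(dimethoxymethyl)-2-oxo-4-(pinacolboryl)cyclohexane-1-carboxylate
Product: 8 allyl (4R,5S,6R)-5-(2-tert-butoxy-2-oxoethyl)-6-formyl-2-oxo-4-(4,4,5,5-tetramethyl-1,3,2-dioxaborolan-2-yl)cyclohexane-1-carboxylate
Conditions: Amberlyst-15, acetone/H2O (20:1), rt
Reagents that add atoms: water, O
Why: Mild acid-catalysed acetal hydrolysis that should spare both esters and the pinacol boronate; the formyl-bearing C6 stays trans to C7, its thermodynamic arrangement.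

Step 5
Reactants: 8 allyl (4R,5S,6R)-5-(2-tert-butoxy-2-oxoethyl)-6-formyl-2-oxo-4-(pinacolboryl)cyclohexane-1-carboxylate; 9 (1-ethoxycarbonylcyclopropyl)triphenylphosphonium tetrafluoroborate
Product: 11 4a-allyl 2-ethyl (7R,8S,8aS)-8-(2-tert-butoxy-2-oxoethyl)-5-oxo-7-(4,4,5,5-tetramethyl-1,3,2-dioxaborolan-2-yl)-3,4,5,6,7,8-hexahydronaphthalene-2,4a(8aH)-dicarboxylate, via phosphorus ylide 10 (not isolated)
Conditions: NaH (1.05 equiv), THF, 0 °C; then 9 (1.2 equiv), THF/HMPA (4:1), rt to 50 °C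
Reagents that add atoms: none
Why: NaH forms the sodium enolate of the β-keto ester, whose C1 opens the doubly activated cyclopropane of 9 at a ring CH2 (homoconjugate substitution), forging C1–C2 and releasing the ester-stabilised ylide 10 at C4. The ylide adds to the formyl carbon C5 on C6 and collapses through the oxaphosphetane with loss of Ph3PO (intramolecular Wittig olefination), forging C4=C5. The closest known reaction is the cyclopropylphosphonium annulation of β-keto ester enolates with this same salt, which gives cyclopentenes, together with its six-ring closures where the nucleophile is flanked by a formyl group. Ring B closes as a six-membered ring by attack of the ylide carbon on the exocyclic C=O (6-exo-trig), and the ring enforces the cis alkene geometry. The only new stereocentre is the quaternary C1, expected from alkylation anti to the C6 formyl group but immaterial because step 6 resets it. The step needs C-alkylation at C1, the sole doubly activated site, and olefination of the aldehyde instead of the C10 ketone, which the much higher reactivity of aldehydes toward ester-stabilised ylides should secure.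

Step 6
Reactants: 11 4a-allyl 2-ethyl (7R,8S,8aS)-8-(2-tert-butoxy-2-oxoethyl)-5-oxo-7-(pinacolboryl)-3,4,5,6,7,8-hexahydronaphthalene-2,4a(8aH)-dicarboxylate
Product: 13 ethyl (4aS,7R,8S,8aS)-8-(2-tert-butoxy-2-oxoethyl)-5-oxo-7-(4,4,5,5-tetramethyl-1,3,2-dioxaborolan-2-yl)-3,4,4a,5,6,7,8,8a-octahydronaphthalene-2-carboxylate, via β-keto acid 12 (not isolated)
Conditions: Pd(PPh3)4 (5 mol%), morpholine (5 equiv), THF, rt; then DBU (0.2 equiv), rt
Reagents that add atoms: none
Why: Tsuji–Trost deallylation (allyl transfer to morpholine) and spontaneous decarboxylation of the β-keto acid give the C10 ketone; base equilibration of the enolisable C1 should give the trans-fused ketone, in which all four ring A substituents are equatorial.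

Step 7
Reactants: 13 ethyl (4aS,7R,8S,8aS)-8-(2-tert-butoxy-2-oxoethyl)-5-oxo-7-(pinacolboryl)-3,4,4a,5,6,7,8,8a-octahydronaphthalene-2-carboxylate
Product: 14 ethyl (4aS,7R,8S,8aS)-8-(2-tert-butoxy-2-oxoethyl)-5-methylidene-7-(4,4,5,5-tetramethyl-1,3,2-dioxaborolan-2-yl)-3,4,4a,5,6,7,8,8a-octahydronaphthalene-2-carboxylate
Conditions: Ph3PCH3Br (1.5 equiv), KOtBu (1.4 equiv), THF, 0 °C to rt
Reagents that add atoms: methyltriphenylphosphonium bromide, C[P+](c1ccccc1)(c1ccccc1)c1ccccc1.[Br-]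
Why: Wittig methylenation of the ketone, which is far more reactive toward the non-stabilised ylide than the two esters; C1 is already in its thermodynamic configuration and the boronate is not a leaving group.

Step 8
Reactants: 14 ethyl (4aS,7R,8S,8aS)-8-(2-tert-butoxy-2-oxoethyl)-5-methylidene-7-(pinacolboryl)-3,4,4a,5,6,7,8,8a-octahydronaphthalene-2-carboxylate
Product: 15 tert-butyl 2-[(1S,2R,4aS,8aS)-7-(hydroxymethyl)-4-methylidene-2-(4,4,5,5-tetramethyl-1,3,2-dioxaborolan-2-yl)-1,2,3,4,4a,5,6,8a-octahydronaphthalen-1-yl]acetate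
Conditions: iBu2AlH (2.2 equiv), CH2Cl2, −78 °C; aq. KNaC4H4O6
Reagents that add atoms: none
Why: 1,2-Reduction of the conjugated ethyl ester to the allylic alcohol (C15); the hindered tert-butyl ester should survive at −78 °C.

Step 9
Reactants: 15 tert-butyl 2-[(1S,2R,4aS,8aS)-7-(hydroxymethyl)-4-methylidene-2-(pinacolboryl)-1,2,3,4,4a,5,6,8a-octahydronaphthalen-1-yl]acetate
Product: 16 tert-butyl 2-[(1S,2R,4aS,8aS)-7-{[(tert-butyldimethylsilyl)oxy]methyl}-4-methylidene-2-(4,4,5,5-tetramethyl-1,3,2-dioxaborolan-2-yl)-1,2,3,4,4a,5,6,8a-octahydronaphthalen-1-yl]acetate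
Conditions: TBSCl (1.2 equiv), imidazole (2 equiv), CH2Cl2, 0 °C to rt
Reagents that add atoms: tert-butyldimethylsilyl chloride, CC(C)(C)[Si](C)(C)Cl
Why: Silylation of the only free hydroxyl, the primary allylic alcohol, so that it cannot compete in step 14.

Step 10
Reactants: 16 tert-butyl 2-[(1S,2R,4aS,8aS)-7-{[(tert-butyldimethylsilyl)oxy]methyl}-4-methylidene-2-(pinacolboryl)-1,2,3,4,4a,5,6,8a-octahydronaphthalen-1-yl]acetate
Product: 17 tert-butyl 2-[(1R,2R,4aS,8aS)-7-{[(tert-butyldimethylsilyl)oxy]methyl}-2-hydroxy-4-methylidene-1,2,3,4,4a,5,6,8a-octahydronaphthalen-1-yl]acetate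
Conditions: 30% H2O2, 2 M NaOH, THF, 0 °C
Reagents that add atoms: hydrogen peroxide, OO
Why: Oxidation of the C–B bond with retention (1,2-shift of carbon from boron to oxygen) gives the equatorial C8 alcohol trans to the C7 arm.

Step 11
Reactants: 17 tert-butyl 2-[(1R,2R,4aS,8aS)-7-{[(tert-butyldimethylsilyl)oxy]methyl}-2-hydroxy-4-methylidene-1,2,3,4,4a,5,6,8a-octahydronaphthalen-1-yl]acetate
Product: 20 tert-butyl 2-[(1S,2R,4aS,8aS)-7-{[(tert-butyldimethylsilyl)oxy]methyl}-2-hydroxy-4-methylidene-1,2,3,4,4a,5,6,8a-octahydronaphthalen-1-yl]prop-2-enoate, via Mannich base 18 (not isolated), via ammonium iodide 19 (not isolated)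
Conditions: LiN(iPr)2 (2.3 equiv), THF, −78 °C; CH2=NMe2+ I− (1.5 equiv), −78 °C to rt; MeI, rt; DBU, rt
Reagents that add atoms: N,N-dimethylmethyleneiminium iodide, C=[N+](C)C.[I-]
Why: α-Methylenation of the only enolisable carbonyl: the lithium ester enolate (the C8 alkoxide is a spectator) undergoes a Mannich reaction, and quaternisation followed by E1cB loss of trimethylamine gives the acrylate.

Step 12
Reactants: 21 (R)-2,2-dimethyl-1,3-dioxolane-4-carbaldehyde
Product: 22 (S)-4-ethynyl-2,2-dimethyl-1,3-dioxolane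
Conditions: dimethyl (1-diazo-2-oxopropyl)phosphonate (1.2 equiv), K2CO3 (2 equiv), MeOH, 0 °C to rt
Reagents that add atoms: dimethyl (1-diazo-2-oxopropyl)phosphonate, COP(=O)(OC)C(=[N+]=[N-])C(C)=O
Why: Seyferth–Gilbert homologation under mild carbonate conditions should keep the α-oxygenated stereocentre intact; the descriptor changes from R to S by priority only.

Step 13
Reactants: 22 (S)-4-ethynyl-2,2-dimethyl-1,3-dioxolane
Product: 23 (S)-2-(2,2-dimethyl-1,3-dioxolan-4-yl)prop-2-enoic acid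
Conditions: Pd(OAc)2 (1 mol%), 2-(diphenylphosphino)pyridine (20 mol%), MsOH (5 mol%), CO (20 bar), H2O (3 equiv), acetone, 50 °C
Reagents that add atoms: carbon monoxide, [C-]#[O+]; water, O
Why: Palladium-catalysed Markovnikov hydroxycarbonylation of the terminal alkyne places the carboxyl group on the internal carbon; acetone as solvent should suppress loss of the acetonide.

Step 14
Reactants: 20 tert-butyl 2-[(1S,2R,4aS,8aS)-7-{[(tert-butyldimethylsilyl)oxy]methyl}-2-hydroxy-4-methylidene-1,2,3,4,4a,5,6,8a-octahydronaphthalen-1-yl]prop-2-enoate; 23 (S)-2-(2,2-dimethyl-1,3-dioxolan-4-yl)prop-2-enoic acid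
Product: 24 tert-butyl 2-[(1S,2S,4aS,8aS)-7-{[(tert-butyldimethylsilyl)oxy]methyl}-2-({2-[(4S)-2,2-dimethyl-1,3-dioxolan-4-yl]prop-2-enoyl}oxy)-4-methylidene-1,2,3,4,4a,5,6,8a-octahydronaphthalen-1-yl]prop-2-enoate
Conditions: PPh3 (2 equiv), DIAD (2 equiv), toluene, 0 °C to rt
Reagents that add atoms: none
Why: Mitsunobu esterification: the carboxylate displaces the equatorial C8 alkoxyphosphonium group with inversion, giving the axial ester cis to the C7 arm; an equatorial leaving group has no antiperiplanar hydrogen, which disfavours elimination.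

Step 15
Reactants: 24 tert-butyl 2-[(1S,2S,4aS,8aS)-7-{[(tert-butyldimethylsilyl)oxy]methyl}-2-({2-[(4S)-2,2-dimethyl-1,3-dioxolan-4-yl]prop-2-enoyl}oxy)-4-methylidene-1,2,3,4,4a,5,6,8a-octahydronaphthalen-1-yl]prop-2-enoate
Product: 27 2-[(1S,2S,4aS,8aS)-2-{[(3S)-3,4-dihydroxy-2-methylidenebutanoyl]oxy}-7-(hydroxymethyl)-4-methylidene-1,2,3,4,4a,5,6,8a-octahydronaphthalen-1-yl]prop-2-enoic acid (target), via trimethylsilyl ester 25 (not isolated), via carboxylic acid 26 (not isolated)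
Conditions: TMSOTf (3 equiv), 2,6-lutidine (5 equiv), CH2Cl2, 0 °C; then AcOH/THF/H2O (3:1:1), 40 °C
Reagents that add atoms: none
Why: Silyl triflate-mediated cleavage of the tert-butyl ester (loss of isobutene under non-protic conditions, so the 1,1-disubstituted alkenes are not protonated), then mild aqueous acid hydrolyses the silyl ester, the primary silyl ether and the acetonide and should leave the C8 ester untouched.

Compound list
1 | allyl acetoacetate (prop-2-en-1-yl 3-oxobutanoate) | CC(=O)CC(=O)OCC=C | starting material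
2 | 2,2-dimethoxyacetaldehyde | COC(OC)C=O | starting material
3 | allyl 2-acetyl-4,4-dimethoxybut-2-enoate (E/Z mixture) | CC(=O)C(=CC(OC)OC)C(=O)OCC=C | intermediate
4 | tert-butyl 4-oxobutanoate | CC(C)(C)OC(=O)CCC=O | starting material
5 | 1-allyl 6-tert-butyl (3R,4R)-2-acetyl-3-(dimethoxymethyl)-4-formylhexanedioate (syn Michael adduct; not isolated) | CC(C)(C)OC(=O)C[C@@H](C=O)[C@@H](C(OC)OC)C(C(C)=O)C(=O)OCC=C | intermediate
6 | allyl (5S,6R)-5-(2-tert-butoxy-2-oxoethyl)-6-(dimethoxymethyl)-2-oxocyclohex-3-ene-1-carboxylate (5,6-trans) | CC(C)(C)OC(=O)C[C@@H]1[C@@H](C(OC)OC)C(C(=O)OCC=C)C(=O)C=C1 | intermediate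
7 | allyl (4R,5S,6R)-5-(2-tert-butoxy-2-oxoethyl)-6-(dimethoxymethyl)-2-oxo-4-(4,4,5,5-tetramethyl-1,3,2-dioxaborolan-2-yl)cyclohexane-1-carboxylate (4,5-trans, 5,6-trans) | CC(C)(C)OC(=O)C[C@@H]1[C@@H](C(OC)OC)C(C(=O)OCC=C)C(=O)C[C@H]1B2OC(C)(C)C(C)(C)O2 | intermediate
8 | allyl (4R,5S,6R)-5-(2-tert-butoxy-2-oxoethyl)-6-formyl-2-oxo-4-(4,4,5,5-tetramethyl-1,3,2-dioxaborolan-2-yl)cyclohexane-1-carboxylate | CC(C)(C)OC(=O)C[C@@H]1[C@@H](C=O)C(C(=O)OCC=C)C(=O)C[C@H]1B2OC(C)(C)C(C)(C)O2 | intermediate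
9 | (1-ethoxycarbonylcyclopropyl)triphenylphosphonium tetrafluoroborate | CCOC(=O)C1(CC1)[P+](c1ccccc1)(c1ccccc1)c1ccccc1.F[B-](F)(F)F | starting material
10 | ester-stabilised ylide: 8 carrying at C1 a 4-ethoxy-4-oxo-3-(triphenylphosphoranylidene)butyl chain (not isolated) | CC(C)(C)OC(=O)C[C@@H]1[C@@H](C=O)C(CCC(C(=O)OCC)=P(c2ccccc2)(c2ccccc2)c2ccccc2)(C(=O)OCC=C)C(=O)C[C@H]1B2OC(C)(C)C(C)(C)O2 | intermediate
11 | 4a-allyl 2-ethyl (7R,8S,8aS)-8-(2-tert-butoxy-2-oxoethyl)-5-oxo-7-(4,4,5,5-tetramethyl-1,3,2-dioxaborolan-2-yl)-3,4,5,6,7,8-hexahydronaphthalene-2,4a(8aH)-dicarboxylate (C4a not controlled) | CC(C)(C)OC(=O)C[C@@H]1[C@H]2C=C(C(=O)OCC)CCC2(C(=O)OCC=C)C(=O)C[C@H]1B3OC(C)(C)C(C)(C)O3 | intermediate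
12 | (7R,8S,8aS)-8-(2-tert-butoxy-2-oxoethyl)-2-(ethoxycarbonyl)-5-oxo-7-(pinacolboryl)-3,4,5,6,7,8-hexahydronaphthalene-4a(8aH)-carboxylic acid (not isolated) | CC(C)(C)OC(=O)C[C@@H]1[C@H]2C=C(C(=O)OCC)CCC2(C(=O)O)C(=O)C[C@H]1B3OC(C)(C)C(C)(C)O3 | intermediate
13 | ethyl (4aS,7R,8S,8aS)-8-(2-tert-butoxy-2-oxoethyl)-5-oxo-7-(4,4,5,5-tetramethyl-1,3,2-dioxaborolan-2-yl)-3,4,4a,5,6,7,8,8a-octahydronaphthalene-2-carboxylate (trans-fused) | CC(C)(C)OC(=O)C[C@@H]1[C@H]2C=C(C(=O)OCC)CC[C@@H]2C(=O)C[C@H]1B3OC(C)(C)C(C)(C)O3 | intermediate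
14 | ethyl (4aS,7R,8S,8aS)-8-(2-tert-butoxy-2-oxoethyl)-5-methylidene-7-(4,4,5,5-tetramethyl-1,3,2-dioxaborolan-2-yl)-3,4,4a,5,6,7,8,8a-octahydronaphthalene-2-carboxylate | CC(C)(C)OC(=O)C[C@@H]1[C@H]2C=C(C(=O)OCC)CC[C@@H]2C(=C)C[C@H]1B3OC(C)(C)C(C)(C)O3 | intermediate
15 | tert-butyl 2-[(1S,2R,4aS,8aS)-7-(hydroxymethyl)-4-methylidene-2-(4,4,5,5-tetramethyl-1,3,2-dioxaborolan-2-yl)-1,2,3,4,4a,5,6,8a-octahydronaphthalen-1-yl]acetate | CC(C)(C)OC(=O)C[C@@H]1[C@H]2C=C(CO)CC[C@@H]2C(=C)C[C@H]1B3OC(C)(C)C(C)(C)O3 | intermediate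
16 | tert-butyl 2-[(1S,2R,4aS,8aS)-7-{[(tert-butyldimethylsilyl)oxy]methyl}-4-methylidene-2-(4,4,5,5-tetramethyl-1,3,2-dioxaborolan-2-yl)-1,2,3,4,4a,5,6,8a-octahydronaphthalen-1-yl]acetate | CC(C)(C)OC(=O)C[C@@H]1[C@H]2C=C(CO[Si](C)(C)C(C)(C)C)CC[C@@H]2C(=C)C[C@H]1B3OC(C)(C)C(C)(C)O3 | intermediate
17 | tert-butyl 2-[(1R,2R,4aS,8aS)-7-{[(tert-butyldimethylsilyl)oxy]methyl}-2-hydroxy-4-methylidene-1,2,3,4,4a,5,6,8a-octahydronaphthalen-1-yl]acetate (hydroxyl equatorial, trans to the C1 arm) | CC(C)(C)OC(=O)C[C@@H]1[C@H]2C=C(CO[Si](C)(C)C(C)(C)C)CC[C@@H]2C(=C)C[C@H]1O | intermediate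
18 | Mannich base: 17 with a (dimethylamino)methyl group on the ester α-carbon (not isolated) | CC(C)(C)OC(=O)C(CN(C)C)[C@@H]1[C@H]2C=C(CO[Si](C)(C)C(C)(C)C)CC[C@@H]2C(=C)C[C@H]1O | intermediate
19 | trimethylammonium iodide of 18 (not isolated) | CC(C)(C)OC(=O)C(C[N+](C)(C)C)[C@@H]1[C@H]2C=C(CO[Si](C)(C)C(C)(C)C)CC[C@@H]2C(=C)C[C@H]1O.[I-] | intermediate
20 | tert-butyl 2-[(1S,2R,4aS,8aS)-7-{[(tert-butyldimethylsilyl)oxy]methyl}-2-hydroxy-4-methylidene-1,2,3,4,4a,5,6,8a-octahydronaphthalen-1-yl]prop-2-enoate | C=C(C(=O)OC(C)(C)C)[C@@H]1[C@H]2C=C(CO[Si](C)(C)C(C)(C)C)CC[C@@H]2C(=C)C[C@H]1O | intermediate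
21 | (R)-2,2-dimethyl-1,3-dioxolane-4-carbaldehyde | O=C[C@H]1COC(C)(C)O1 | starting material
22 | (S)-4-ethynyl-2,2-dimethyl-1,3-dioxolane | C#C[C@H]1COC(C)(C)O1 | intermediate
23 | (S)-2-(2,2-dimethyl-1,3-dioxolan-4-yl)prop-2-enoic acid | OC(=O)C(=C)[C@H]1COC(C)(C)O1 | intermediate
24 | tert-butyl 2-[(1S,2S,4aS,8aS)-7-{[(tert-butyldimethylsilyl)oxy]methyl}-2-({2-[(4S)-2,2-dimethyl-1,3-dioxolan-4-yl]prop-2-enoyl}oxy)-4-methylidene-1,2,3,4,4a,5,6,8a-octahydronaphthalen-1-yl]prop-2-enoate (ester axial, cis to the C1 arm) | C=C(C(=O)OC(C)(C)C)[C@@H]1[C@H]2C=C(CO[Si](C)(C)C(C)(C)C)CC[C@@H]2C(=C)C[C@@H]1OC(=O)C(=C)[C@H]3COC(C)(C)O3 | intermediate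
25 | trimethylsilyl ester corresponding to 24 (not isolated) | C=C(C(=O)O[Si](C)(C)C)[C@@H]1[C@H]2C=C(CO[Si](C)(C)C(C)(C)C)CC[C@@H]2C(=C)C[C@@H]1OC(=O)C(=C)[C@H]3COC(C)(C)O3 | intermediate
26 | carboxylic acid corresponding to 24, silyl ether and acetonide still in place (not isolated) | C=C(C(=O)O)[C@@H]1[C@H]2C=C(CO[Si](C)(C)C(C)(C)C)CC[C@@H]2C(=C)C[C@@H]1OC(=O)C(=C)[C@H]3COC(C)(C)O3 | intermediate
27 | 2-[(1S,2S,4aS,8aS)-2-{[(3S)-3,4-dihydroxy-2-methylidenebutanoyl]oxy}-7-(hydroxymethyl)-4-methylidene-1,2,3,4,4a,5,6,8a-octahydronaphthalen-1-yl]prop-2-enoic acid | C=C(C(=O)O)[C@@H]1[C@H]2C=C(CO)CC[C@@H]2C(=C)C[C@@H]1OC(=O)C(=C)[C@H](O)CO | target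

Total step count: 15. Longest linear sequence: 13 steps (steps 1 to 11, 14 and 15); steps 12 and 13 make the side-chain acid.

Steps most likely to fail

Step 5 (key step). The hindered tertiary enolate may open the cyclopropane too slowly, so that O-alkylation, aldehyde self-condensation or olefination at the C10 ketone compete. The fallback sets out from 8 and separates the two bond formations. The sodium enolate of 8 (NaH, DMF, NaI) is alkylated by SN2 with ethyl 4-bromo-2-(diethoxyphosphoryl)butanoate F1 (from triethyl phosphonoacetate, NaH and 1,2-dibromoethane), giving the C1-alkylated phosphonate keto aldehyde F2. An intramolecular Horner–Wadsworth–Emmons olefination of F2 (LiCl, DBU, MeCN) then closes ring B, and the route is rejoined at 11.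

Step 2. Facial control at C6 in the enamine Michael addition may be incomplete (syn/anti leakage); after C7 equilibration this would lower the enantiomeric purity. The fallback sets out from 3 and 4 and moves the stereocontrol to a chiral Lewis acid. Aldehyde 4 is converted (TBSOTf, Et3N) into its (Z)-enol silyl ether F3. Cu(OTf)2 with a chiral tert-butyl bis(oxazoline) ligand, which chelates the alkylidene β-keto ester 3, catalyses a Mukaiyama–Michael addition in its hetero-Diels–Alder form to give the all-cis dihydropyran F4, with C6 set by the ligand. Buffered Bu4NF unmasks the aldehyde and piperidinium acetate effects the aldol condensation to the cis-cyclohexenone F5. F5 equilibrates at C7 under the same amine conditions, and the route is rejoined at 6.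

Step 14. Substitution at the hindered secondary carbinol may be slow, with elimination or acylation with retention taking over. The fallback sets out from 20 and replaces the SN2 inversion by reagent-controlled reduction. Dess–Martin periodinane (NaHCO3 buffer) gives the β,γ-unsaturated ketone F6. LiBH(sBu)3 (1.05 equiv, THF, −78 °C) delivers hydride from the equatorial side to give the axial alcohol F7, the C8 epimer of 20. Yamaguchi esterification of F7 with 23 (2,4,6-trichlorobenzoyl chloride, Et3N, DMAP, toluene) rejoins the route at 24.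

Further compounds
F1 | step 5 | ethyl 4-bromo-2-(diethoxyphosphoryl)butanoate | CCOC(=O)C(CCBr)P(=O)(OCC)OCC
F2 | step 5 | allyl (4R,5S,6R)-5-(2-tert-butoxy-2-oxoethyl)-1-[3-(diethoxyphosphoryl)-4-ethoxy-4-oxobutyl]-6-formyl-2-oxo-4-(4,4,5,5-tetramethyl-1,3,2-dioxaborolan-2-yl)cyclohexane-1-carboxylate | CC(C)(C)OC(=O)C[C@@H]1[C@@H](C=O)C(CCC(C(=O)OCC)P(=O)(OCC)OCC)(C(=O)OCC=C)C(=O)C[C@H]1B2OC(C)(C)C(C)(C)O2
F3 | step 2 | tert-butyl (Z)-4-[(tert-butyldimethylsilyl)oxy]but-3-enoate | CC(C)(C)OC(=O)C/C=C\O[Si](C)(C)C(C)(C)C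
F4 | step 2 | allyl 3-(2-tert-butoxy-2-oxoethyl)-2-[(tert-butyldimethylsilyl)oxy]-4-(dimethoxymethyl)-6-methyl-3,4-dihydro-2H-pyran-5-carboxylate (2,3,4-all-cis) | CC(C)(C)OC(=O)C[C@@H]1[C@H](O[Si](C)(C)C(C)(C)C)OC(C)=C(C(=O)OCC=C)[C@@H]1C(OC)OC
F5 | step 2 | allyl (5R,6R)-5-(2-tert-butoxy-2-oxoethyl)-6-(dimethoxymethyl)-2-oxocyclohex-3-ene-1-carboxylate (5,6-cis epimer of 6) | CC(C)(C)OC(=O)C[C@H]1[C@@H](C(OC)OC)C(C(=O)OCC=C)C(=O)C=C1
F6 | step 14 | tert-butyl 2-[(1S,4aS,8aS)-7-{[(tert-butyldimethylsilyl)oxy]methyl}-4-methylidene-2-oxo-1,2,3,4,4a,5,6,8a-octahydronaphthalen-1-yl]prop-2-enoate | C=C(C(=O)OC(C)(C)C)[C@@H]1[C@H]2C=C(CO[Si](C)(C)C(C)(C)C)CC[C@@H]2C(=C)CC1=O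
F7 | step 14 | tert-butyl 2-[(1S,2S,4aS,8aS)-7-{[(tert-butyldimethylsilyl)oxy]methyl}-2-hydroxy-4-methylidene-1,2,3,4,4a,5,6,8a-octahydronaphthalen-1-yl]prop-2-enoate (hydroxyl axial, cis to the C1 arm) | C=C(C(=O)OC(C)(C)C)[C@@H]1[C@H]2C=C(CO[Si](C)(C)C(C)(C)C)CC[C@@H]2C(=C)C[C@@H]1O
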